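The numbers of this flask belong to no real substance; the run is a simulation.

Think in reciprocal seconds: a first-order constant is one reciprocal time, and such constants add.

| flask | solid substrate | reagent | initiator | time |
|---|---|---|---|---|
| north-east | 20 mM | 12.0 mM (fed, over 4.0 min) | 1.0 mM | 10 min |
| south-west | 20 mM | 25.0 mM (fed, over 4.0 min) | 1.0 mM | 10 min |
| south | 20 mM | 50.0 mM (fed, over 4.0 min) | 1.0 mM | 10 min |
| east | 20 mM | 100 mM (fed, over 4.0 min) | 1.0 mM | 10 min |

    2 second chain carrier → ended chains B (k1 = 6.4 × 10⁶ M⁻¹ s⁻¹)
    initiator → 2 initiating radical (k2 = 6.3 × 10⁻⁴ s⁻¹)
    reagent + first chain carrier → target + second chain carrier (k3 = 85000 M⁻¹ s⁻¹)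
    starting material + target → side product (k4 = 0.24 M⁻¹ s⁻¹)
    solid substrate ⇌ starting material, rate k5*(cs5 - [starting material]) while solid is left; crystals form when [starting material] > cs5 (cs5 = 1.4 mM, k5 = 0.012 s⁻¹)
    first chain carrier → ended carrier (k6 = 0.35 s⁻¹)
    starting material ⇌ dormant form (K7 = 6.9, k7 = 0.0019 s⁻¹)
    2 first chain carrier → ended chains A (k8 = 2 × 10⁷ M⁻¹ s⁻¹)
    starting material + initiating radical → capped initiator + first chain carrier (k9 = 3.6 × 10⁵ M⁻¹ s⁻¹)
    starting material + second chain carrier → by-product + first chain carrier (k10 = 28000 M⁻¹ s⁻¹)

- a species is counted by the solid substrate in it: one ended chains A or side product counts as two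
- a step written with two of one species runs at k times the square of its concentration and takes two of it each time
- given per volume of solution although it is solid: solid substrate
- at the start none of the solid substrate is in solution
- "hardly changes" means that all values lie within two and a half points (for a concentration: within two and a half percent of the largest)
- run time (north-east): 10 min

- amount of target at the end, in percent of the solid substrate charged for north-east, south-west, south, east, in this order
- how the row runs (hardly changes / rises, then falls / rises all the way / falls all the way / falls, then rises)

Examiner: How fast does the chain take dissolved starting material?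

Candidate: Initiator makes radicals, and the meeting of two second chain carrier ends chains. Balancing the two gives a level equal to the square root of initiator constant times initiator over ending constant. In powers of ten, the root simply halves the exponent: 3.14 × 10⁻⁴ mM. Multiply that level by the constant 28000 M⁻¹ s⁻¹ of the step between starting material and second chain carrier. The product is the chain constant, the pseudo-first-order rate at which the chain takes starting material: 0.00878 s⁻¹. It holds no reagent term.

Examiner: Does that level arrive in time?

Candidate: Yes. Its half-life by the ending step is 0.249 s, far shorter than the run of 10 min.

Examiner: What does it yield?

Candidate: With solution empty, the solid delivers 8.40 × 10⁻⁴ s⁻¹ of its charge. Three constants share that stream: the slowing of dissolving, 0.012 s⁻¹; the chain; and the passage to dormant form, 0.0019 s⁻¹. The chain's share is 38.7%. Dissolved starting material sits near 3.70% of the charge. Held for the whole run, that share of the stream gives target at 19.5% of the charge, as an estimate.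

Examiner: North-east has the smallest dose. Is reagent not the limiting reagent there?

Candidate: Its whole charge is 60.0% of the substrate charge, above my figure. It arrives at 0.00250 s⁻¹ of the substrate charge, while the chain asks 3.25 × 10⁻⁴ s⁻¹. After 1.00 min of feed, with the fed reagent counted as unused, first chain carrier leaves by reagent at 255 s⁻¹, and second chain carrier leaves by starting material at 20.7 s⁻¹. So in north-east second chain carrier is the resting state.

Examiner: But initiator fades.

Candidate: It does, with a half-life of 18 min, longer than the run. The chain constant follows the root and ends at 82.8% of its start. That pulls my figure down somewhat. I commit to a little under 19.5%, and a flat row.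

The forecast gave 14.9%, 15%, 15% and 15%, a row that hardly changes, on the ground that “The reagent dose barely matters”. Its number is lower than mine, and the shape is the same.

The flasks give 17.8%, 17.8%, 17.9% and 17.9%: the row hardly changes. In north-east at 4.56 min, the chain took starting material with a half-life of 1.4 min, much shorter than the 68 min with which target went to side product. That second time is longer than the run, and north-east ends with target at 17.8% and side product at 1.79%. Scaled by the root of initiator left, the chain constant in north-east at 10.0 min is 0.00727 s⁻¹, and the second chain carrier found there gives 0.00725 s⁻¹. In south-west at 100 min, with 2.28% of initiator left, scaling gives 0.00133 s⁻¹, and the carrier found gives 0.00133 s⁻¹.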